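**Retrosynthetic overview**

1. Numbering used below (elemanolide): C10 is the quaternary carbon (C14 methyl, C1=C2 vinyl); C5 carries C4(=C3H2)–C15H2OH; C6 carries the lactone oxygen; C7 carries C11(=C13H2)–C12(=O); C8 carries the ester; C9 is the ring CH2. α is the face of O6, O8 and C1; β is the face of C14.
2. Late disconnections: the C8 ester (Steglich; acid from methyl (R)-3-hydroxy-2-methylpropanoate), C11=C13 (lactone α-methylenation), C4=C3 with C15–OH (aldehyde α-methylenation, 1,2-reduction), C1=C2 (Wittig) and C8–OH with C7–H (hydroboration of C7=C8) lead back to a bicyclic lactone aldehyde.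
3. Key disconnection: C5–C6 and C9–C10 are cut together as a [4+2] cycloaddition between the diene C6=C7–C8=C9 of a 2-silyloxy-4-vinylfuran and the C5=C10 double bond of an (E)-2-methyl-2-enal.
4. Enabling feature: the γ-lactone ring O–C12–C11–C7–C6 can be drawn at the furan (butenolide dienolate) level. There C6, still bonded to the lactone oxygen, is γ to the C12 carbonyl and therefore nucleophilic, and a vinyl group (C8=C9) on C7 completes a 1,3-diene whose ends are exactly C6 and C9.
5. Ring order: the five-membered lactone ring is present from the start (bromofuranone, then the furan); the cyclohexane ring is closed around it in the key step; no other ring is formed.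

Key step: step 4

Assumption: the (S)-oxazaborolidinium catalyst of step 4 is taken to expose the enal face that is Re at C10; if a test reaction shows the opposite sense, its (R)-antipode is used and nothing else changes.

**Step 1**
Reactants: 1 3-[(tert-butyldimethylsilyl)oxy]propanal; 2 2-(triphenylphosphoranylidene)propanal
Product: 3 (E)-5-[(tert-butyldimethylsilyl)oxy]-2-methylpent-2-enal
Conditions: toluene, 90 °C
Reagents that add atoms: none
Why: Wittig olefination with a stabilised ylide should give the (E)-enal (C4 cis to C14 across C5=C10), the geometry that later fixes the C5/C10 relationship.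

**Step 2**
Reactants: 4 4-bromofuran-2(5H)-one; 5 tributyl(vinyl)stannane
Product: 6 4-vinylfuran-2(5H)-one
Conditions: Pd(PPh3)4 (5 mol %), 1,4-dioxane, 80 °C; product stored cold and used soon
Reagents that add atoms: none
Why: Stille cross-coupling at the vinylogous acyl bromide (oxidative addition to zerovalent palladium, transmetallation from tin, reductive elimination) is well precedented for 4-halofuranones and brings in C8=C9.

**Step 3**
Reactants: 6 4-vinylfuran-2(5H)-one
Product: 7 2-[(triisopropylsilyl)oxy]-4-vinylfuran
Conditions: iPr3SiOTf, Et3N, CH2Cl2, 0 °C; pentane extraction, used at once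
Reagents that add atoms: triisopropylsilyl trifluoromethanesulfonate, CC(C)[Si](OS(=O)(=O)C(F)(F)F)(C(C)C)C(C)C
Why: Soft enolisation at C6 and O-silylation of the butenolide dienolate is the standard way to aromatic 2-silyloxyfurans.

**Step 4**
Reactants: 7 2-[(triisopropylsilyl)oxy]-4-vinylfuran; 3 (E)-5-[(tert-butyldimethylsilyl)oxy]-2-methylpent-2-enal
Product: 9 bicyclic lactone aldehyde (C1 formyl on C10 and C7=C8), via silyl ketene acetal cycloadduct 8 (not isolated)
Conditions: (S)-3,3-diphenyl-1-(o-tolyl)tetrahydro-1H,3H-pyrrolo[1,2-c][1,3,2]oxazaborole protonated by Tf2NH (20 mol %), CH2Cl2, −78 to −40 °C; then Bu4NF, AcOH, THF, −78 °C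
Reagents that add atoms: none
Why: Proposed new method: the catalyst-bound (E)-enal 3 is attacked at its β-carbon C5 by C6 of 7 (the γ-carbon of the silyl dienolate, the most nucleophilic site of a 2-silyloxyfuran) and the developing enolate carbon C10 closes onto C9 at the end of the vinyl group, an asynchronous concerted [4+2] cycloaddition across the exocyclic diene C6=C7–C8=C9; the closest known reactions are the vinylogous Mukaiyama–Michael addition of 2-silyloxyfurans to enals and the extra-annular Diels–Alder reactions of 3-vinylfurans and 3-vinylindoles under chiral Lewis-acid catalysis. The cyclohexane ring C5–C6–C7–C8–C9–C10 is the only ring closed, by [4+2] cycloaddition onto the lactone ring already present as the furan. C5 and C10 follow from the (E)-geometry of 3 by suprafacial addition (C4 cis to C14), C6 from the endo orientation of the formyl group, which puts the furan oxygen (the outside substituent of the diene) cis to C1 and trans to C4, and the absolute sense from the catalyst. The step needs C6-to-C5 regiochemistry, secured because C6 is the dienolate terminus and C5 the unhindered β-carbon while C10 becomes quaternary only in the later-formed bond; it needs endo selectivity, favoured because only H and CHO then lie under the diene; and it needs conjugate rather than 1,2-addition to the aldehyde, for which the bulky catalyst and the α-methyl group are relied on. Fluoride release of the dienolate and kinetic protonation at C11 at −78 °C should leave the C7=C8 double bond in place.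

**Step 5**
Reactants: 9 bicyclic lactone aldehyde
Product: 10 diol (C1 primary alcohol and 8α-OH with 7α-H and trans-fused lactone)
Conditions: BH3·THF (2.2 equiv), THF, 0 °C; then 30% H2O2, pH 7 phosphate buffer, 0 °C to rt
Reagents that add atoms: hydrogen peroxide, OO
Why: Hydroboration–oxidation: borane reduces the aldehyde and adds syn and anti-Markovnikov to C7=C8 from the α-face, away from the axial C14 methyl that is 1,3 to C8, so that 7-H and 8-OH should both be α and the lactone trans-fused.

**Step 6**
Reactants: 10 diol
Product: 11 aldehyde (C1 formyl and free 8α-OH)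
Conditions: 2,2,6,6-tetramethylpiperidin-1-oxyl (10 mol %), PhI(OAc)2, CH2Cl2, rt
Reagents that add atoms: none
Why: Oxoammonium (TEMPO) oxidation takes the primary C1 alcohol in preference to the hindered secondary C8 alcohol, and the trans-fused lactone keeps C1 and O8 equatorial so that no lactol can form.

**Step 7**
Reactants: 11 aldehyde
Product: 12 vinyl lactone (C1=C2 installed)
Conditions: Ph3PCH3Br, KN(SiMe3)2 (ylide 2.2 equiv), THF, 0 °C
Reagents that add atoms: methyltriphenylphosphonium bromide, C[P+](c1ccccc1)(c1ccccc1)c1ccccc1.[Br-]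
Why: Wittig methylenation of the hindered but non-enolisable C1 aldehyde gives the vinyl group on the quaternary carbon; no stereocentre is touched.

**Step 8**
Reactants: 12 vinyl lactone
Product: 13 diol (free C15 and C8 hydroxyls)
Conditions: HF·pyridine, pyridine, THF, 0 °C to rt
Reagents that add atoms: none
Why: Fluoride cleavage of the primary silyl ether; lactone, vinyl group and secondary alcohol are inert.

**Step 9**
Reactants: 13 diol
Product: 14 aldehyde (C15 formyl on the C4 methylene)
Conditions: 2,2,6,6-tetramethylpiperidin-1-oxyl (10 mol %), PhI(OAc)2, CH2Cl2, rt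
Reagents that add atoms: none
Why: TEMPO oxidation again selects the primary alcohol over the secondary C8 alcohol.

**Step 10**
Reactants: 14 aldehyde
Product: 16 allylic alcohol (C4=C3H2 and C15H2OH), via enal 15 (not isolated)
Conditions: CH2=NMe2+ I− (2.5 equiv), Et3N, CH2Cl2, rt; then NaBH4, CeCl3·7H2O, MeOH, −78 °C
Reagents that add atoms: N,N-dimethylmethyleneiminium iodide (Eschenmoser's salt), C=[N+](C)C.[I-]
Why: Mannich reaction of the aldehyde with loss of dimethylamine (aldehyde α-methylenation) and immediate Luche 1,2-reduction of the sensitive 2-substituted acrolein should give the C4(=CH2)CH2OH unit without touching the saturated lactone or C5.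

**Step 11**
Reactants: 16 allylic alcohol
Product: 17 C15 silyl ether (free 8α-OH)
Conditions: tBuMe2SiCl (1.05 equiv), imidazole, CH2Cl2, −20 to 0 °C
Reagents that add atoms: tert-butyldimethylsilyl chloride, CC(C)(C)[Si](C)(C)Cl
Why: Silylation is much faster at the unhindered primary allylic alcohol than at the secondary C8 alcohol flanked by C7 and C9.

**Step 12**
Reactants: 17 C15 silyl ether
Product: 20 α-methylene lactone (C11=C13), via Mannich base 18 (not isolated), via methiodide 19 (not isolated)
Conditions: LiN(iPr)2 (2.5 equiv), THF, −78 °C (inverse addition); CH2=NMe2+ I−, −78 °C; AcOH quench; then MeI, MeOH, rt; then aq. NaHCO3, CH2Cl2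
Reagents that add atoms: N,N-dimethylmethyleneiminium iodide (Eschenmoser's salt), C=[N+](C)C.[I-]
Why: Lactone α-methylenation by Mannich reaction of the enolate (the C8 alkoxide is formed alongside and never meets neutral lactone because of the inverse addition), then exhaustive methylation and Hofmann-type elimination; the C11 configuration of 18 and 19 is not controlled and is lost.

**Step 13**
Reactants: 21 methyl (R)-3-hydroxy-2-methylpropanoate
Product: 22 methyl (R)-3-[(tert-butyldimethylsilyl)oxy]-2-methylpropanoate
Conditions: tBuMe2SiCl, imidazole, DMF, rt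
Reagents that add atoms: tert-butyldimethylsilyl chloride, CC(C)(C)[Si](C)(C)Cl
Why: Routine silylation of the primary alcohol; the α-stereocentre is not involved.

**Step 14**
Reactants: 22 methyl (R)-3-[(tert-butyldimethylsilyl)oxy]-2-methylpropanoate
Product: 23 (R)-3-[(tert-butyldimethylsilyl)oxy]-2-methylpropanoic acid
Conditions: LiOH, THF/H2O, 0 °C; then 1 M HCl to pH 3
Reagents that add atoms: lithium hydroxide, [Li+].[OH-]
Why: Saponification at 0 °C should leave the α-stereocentre intact.

**Step 15**
Reactants: 20 α-methylene lactone; 23 (R)-3-[(tert-butyldimethylsilyl)oxy]-2-methylpropanoic acid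
Product: 24 bis-silyl ether of the target
Conditions: N,N'-dicyclohexylcarbodiimide, 4-(dimethylamino)pyridine (10 mol %), CH2Cl2, 0 °C to rt
Reagents that add atoms: none
Why: Steglich esterification acylates the only free hydroxyl with retention at C8.

**Step 16**
Reactants: 24 bis-silyl ether of the target
Product: 25 target CNP0133858.1
Conditions: HF·pyridine, pyridine, THF, 0 °C to rt
Reagents that add atoms: none
Why: Fluoride cleavage of both primary silyl ethers under mildly acidic, non-nucleophilic conditions that spare the α-methylene lactone and the two esters.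

**Compound list**

1 | 3-[(tert-butyldimethylsilyl)oxy]propanal | O=CCCO[Si](C)(C)C(C)(C)C | starting material
2 | 2-(triphenylphosphoranylidene)propanal | CC(C=O)=P(c1ccccc1)(c1ccccc1)c1ccccc1 | starting material
3 | (E)-5-[(tert-butyldimethylsilyl)oxy]-2-methylpent-2-enal | O=C/C(C)=C/CCO[Si](C)(C)C(C)(C)C | intermediate
4 | 4-bromofuran-2(5H)-one | O=C1C=C(Br)CO1 | starting material
5 | tributyl(vinyl)stannane | C=C[Sn](CCCC)(CCCC)CCCC | starting material
6 | 4-vinylfuran-2(5H)-one | C=CC1=CC(=O)OC1 | intermediate
7 | 2-[(triisopropylsilyl)oxy]-4-vinylfuran | C=Cc1coc(O[Si](C(C)C)(C(C)C)C(C)C)c1 | intermediate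
8 | cycloadduct: 12-O-triisopropylsilyl ketene acetal of 9 (C7=C8 and C11=C12; 5α-H, 6β-H, 10β-CH3, C1 formyl α) | O=C[C@]1(C)CC=C2C=C(O[Si](C(C)C)(C(C)C)C(C)C)O[C@@H]2[C@H]1CCO[Si](C)(C)C(C)(C)C | intermediate
9 | (6R,7S,7aR)-7-[2-(tert-butyldimethylsilyloxy)ethyl]-6-methyl-2-oxo-2,3,5,6,7,7a-hexahydro-1-benzofuran-6-carbaldehyde (C1 formyl α on C10, 10β-CH3, 5α-H, 6β-H, C7=C8) | O=C[C@]1(C)CC=C2CC(=O)O[C@@H]2[C@H]1CCO[Si](C)(C)C(C)(C)C | intermediate
10 | diol: C10 carries CH2OH (C1, α) and CH3 (β); 8α-OH; trans-fused 6α,12-lactone with C11H2; C5 carries β-CH2CH2OSi(tBu)Me2; 5α-H, 6β-H, 7α-H, 8β-H | OC[C@]1(C)C[C@H](O)[C@H]2CC(=O)O[C@@H]2[C@H]1CCO[Si](C)(C)C(C)(C)C | intermediate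
11 | aldehyde: as 10 with C1 as CHO | O=C[C@]1(C)C[C@H](O)[C@H]2CC(=O)O[C@@H]2[C@H]1CCO[Si](C)(C)C(C)(C)C | intermediate
12 | vinyl lactone: as 11 with C1=C2 vinyl on C10 | C=C[C@]1(C)C[C@H](O)[C@H]2CC(=O)O[C@@H]2[C@H]1CCO[Si](C)(C)C(C)(C)C | intermediate
13 | diol: as 12 with C5 carrying β-CH2CH2OH | C=C[C@]1(C)C[C@H](O)[C@H]2CC(=O)O[C@@H]2[C@H]1CCO | intermediate
14 | aldehyde: as 12 with C5 carrying β-CH2CHO | C=C[C@]1(C)C[C@H](O)[C@H]2CC(=O)O[C@@H]2[C@H]1CC=O | intermediate
15 | enal: as 12 with C5 carrying β-C(=CH2)CHO | C=C[C@]1(C)C[C@H](O)[C@H]2CC(=O)O[C@@H]2[C@H]1C(=C)C=O | intermediate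
16 | allylic alcohol: as 12 with C5 carrying β-C(=CH2)CH2OH | C=C[C@]1(C)C[C@H](O)[C@H]2CC(=O)O[C@@H]2[C@H]1C(=C)CO | intermediate
17 | C15 silyl ether: as 16 with C15–OSi(tBu)Me2, free 8α-OH | C=C[C@]1(C)C[C@H](O)[C@H]2CC(=O)O[C@@H]2[C@H]1C(=C)CO[Si](C)(C)C(C)(C)C | intermediate
18 | Mannich base: 17 with CH2NMe2 at C11 (one C11 epimer drawn; not controlled) | C=C[C@]1(C)C[C@H](O)[C@H]2[C@H](CN(C)C)C(=O)O[C@@H]2[C@H]1C(=C)CO[Si](C)(C)C(C)(C)C | intermediate
19 | methiodide of 18 | C=C[C@]1(C)C[C@H](O)[C@H]2[C@H](C[N+](C)(C)C)C(=O)O[C@@H]2[C@H]1C(=C)CO[Si](C)(C)C(C)(C)C.[I-] | intermediate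
20 | α-methylene lactone: 17 with C11=C13H2 | C=C[C@]1(C)C[C@H](O)[C@H]2C(=C)C(=O)O[C@@H]2[C@H]1C(=C)CO[Si](C)(C)C(C)(C)C | intermediate
21 | methyl (R)-3-hydroxy-2-methylpropanoate | C[C@H](CO)C(=O)OC | starting material
22 | methyl (R)-3-[(tert-butyldimethylsilyl)oxy]-2-methylpropanoate | C[C@H](CO[Si](C)(C)C(C)(C)C)C(=O)OC | intermediate
23 | (R)-3-[(tert-butyldimethylsilyl)oxy]-2-methylpropanoic acid | C[C@H](CO[Si](C)(C)C(C)(C)C)C(=O)O | intermediate
24 | bis-silyl ether of the target (C15–O and side-chain O as tert-butyldimethylsilyl ethers) | C=C[C@]1(C)C[C@H](OC(=O)[C@H](C)CO[Si](C)(C)C(C)(C)C)[C@H]2C(=C)C(=O)O[C@@H]2[C@H]1C(=C)CO[Si](C)(C)C(C)(C)C | intermediate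
25 | CNP0133858.1: (3aR,4S,6S,7R,7aR)-6-ethenyl-7-(3-hydroxyprop-1-en-2-yl)-6-methyl-3-methylidene-2-oxo-octahydro-1-benzofuran-4-yl (2R)-3-hydroxy-2-methylpropanoate | C=C[C@]1(C)C[C@H](OC(=O)[C@H](C)CO)[C@H]2C(=C)C(=O)O[C@@H]2[C@H]1C(=C)CO | target

**Step count**

Total steps: 16. Longest linear sequence: 13 steps (from 4: steps 2 to 12, then 15 and 16).

**Steps most likely to fail**

Step 4 (proposed new method). Possible failures:
- 1,2-addition of the silyloxyfuran to the aldehyde (vinylogous aldol) instead of conjugate addition;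
- attack through C11 instead of C6;
- protodesilylation or dimerisation of 7 before it reacts;
- erosion of endo selectivity;
- protonation of the dienolate at C8, which would move the double bond into conjugation.

Fallback with known reactions, from 7 and 3, back at 9: the two bonds are made one after the other. A vinylogous Mukaiyama–Michael addition of 7 to 3 under the same oxazaborolidinium catalysis at −78 °C, with fluoride work-up, would give the open-chain butenolide aldehyde F1 (C5–C6 made, C10 still epimeric). Catalytic pyrrolidine and AcOH would then convert the aldehyde into its enamine, whose C10 adds in an intramolecular 1,6-Michael reaction to C9 of the 4-vinylbutenolide. Protonation of the resulting lactone dienolate at C11 returns 9, after separation of any C10 epimer.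

Step 5. Possible failures: borane delivery from the β-face (cis-lactone, 8β-OH), partial reduction of the lactone, or isomerisation of 9 to the conjugated butenolide before hydroboration.

Fallback from 9, back at 11 (step 6 is then not needed): dimethyldioxirane in acetone at −20 °C should epoxidise C7=C8 from the α-face to the epoxide F2. Et3N in CH2Cl2 would open it through the lactone enolate (E1cB) to the 8α-hydroxy butenolide F3. Hydroxyl-directed hydrogenation with H2 and [Ir(cod)(PCy3)(py)]PF6 in CH2Cl2 would deliver hydrogen to C7 on the face of the 8α-OH and give 11.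

Step 12. Possible failures: migration of the lactone from O6 to O8 through the C8 alkoxide, incomplete dianion formation, or retro-Mannich loss during quaternisation.

Fallback from 17, back at 20: the C8 hydroxyl is masked first. Me3SiCl and imidazole would give the trimethylsilyl ether F4. Enolisation with LiN(iPr)2 (1.1 equiv), Eschenmoser's salt, MeI and aq. NaHCO3 as in step 12 would give the α-methylene lactone F5. Citric acid in MeOH at 0 °C would remove only the trimethylsilyl group and return 20.

**Further compounds**

F1 | step 4 | butenolide aldehyde: 4-vinylfuran-2(5H)-one carrying at its C5 (= C6) the chain CH(CH2CH2OSi(tBu)Me2)–CH(CH3)–CHO; C6 and C5 as in 9, C10 epimeric | C=CC1=CC(=O)O[C@@H]1[C@@H](CCO[Si](C)(C)C(C)(C)C)C(C)C=O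
F2 | step 5 | 7α,8α-epoxide of 9 | O=C[C@]1(C)C[C@H](O3)[C@]32CC(=O)O[C@@H]2[C@H]1CCO[Si](C)(C)C(C)(C)C
F3 | step 5 | 8α-hydroxy butenolide aldehyde (C7=C11, C1 formyl) | O=C[C@]1(C)C[C@H](O)C2=CC(=O)O[C@@H]2[C@H]1CCO[Si](C)(C)C(C)(C)C
F4 | step 12 | 8-O-trimethylsilyl ether of 17 | C=C[C@]1(C)C[C@H](O[Si](C)(C)C)[C@H]2CC(=O)O[C@@H]2[C@H]1C(=C)CO[Si](C)(C)C(C)(C)C
F5 | step 12 | 8-O-trimethylsilyl ether of 20 | C=C[C@]1(C)C[C@H](O[Si](C)(C)C)[C@H]2C(=C)C(=O)O[C@@H]2[C@H]1C(=C)CO[Si](C)(C)C(C)(C)C
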